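**Plan**

- Lactone numbering: O1, C2 (C=O), C3 (=CH2), C4 (CO2H), C5 (chain). The retrosynthesis cuts, in order, the terminal O–acetyl bond, the exocyclic C3=CH2 bond, the lactone O1–C2 bond together with the C5–H bond (back to a 5-ketone), and the C4–C5 bond.
- Forward: 1,14-tetradecanediol becomes a C14 acetoxy aldehyde whose formyl carbon (future C5) is joined to dimethyl maleate (future C4, C3, C2 and the carboxyl carbon) by a Stetter reaction. The only ring, the γ-lactone, closes directly after the ketone reduction. The C3 methylene follows, and the acetate, which is lost in the ester hydrolysis, is put back in the last step.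
- Enabling feature: C5 is a carbinol carbon bonded to C4, and in the ring-opened 5-oxo diester C4 is a CH between a ketone and an ester that loses its configuration freely. One enantioselective reduction under equilibrating conditions can therefore fix C5 and C4 together.
- Stereochemistry: both centres (4S,5R, trans) come from the ketoreductase in step 4. The trans lactone is also the thermodynamic C4 epimer, and after step 7 the molecule meets no base.

Key step: step 4

Assumption: a panel ketoreductase that accepts the long-chain keto diester with (4S,5R) selectivity is taken to be available; the C5 sense required is that of the (R)-3-hydroxyacyl-forming reductases.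

**Route**

Step 1
Reactants: 1 1,14-tetradecanediol
Product: 2 14-hydroxytetradecyl acetate
Conditions: Ac2O (0.5 equiv per diol), pyridine, 4-(dimethylamino)pyridine (cat.), THF, 0 °C to rt; unreacted diol recovered
Reagents that add atoms: acetic anhydride, CC(=O)OC(C)=O
Why: Statistical monoacylation (nucleophilic acyl substitution) of a symmetrical diol with a deficit of anhydride should stop largely at the monoacetate, which is separable from recovered diol and a little diacetate.

Step 2
Reactants: 2 14-hydroxytetradecyl acetate
Product: 3 14-oxotetradecyl acetate
Conditions: TEMPO (2,2,6,6-tetramethylpiperidin-1-oxyl, cat.), PhI(OAc)2, CH2Cl2, rt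
Reagents that add atoms: none
Why: The oxoammonium-mediated TEMPO/PhI(OAc)2 oxidation should take the primary alcohol to the aldehyde without over-oxidation and leave the acetate untouched.

Step 3
Reactants: 3 14-oxotetradecyl acetate; 4 dimethyl maleate
Product: 5 rac-dimethyl 2-(14-acetoxytetradecanoyl)butanedioate
Conditions: 3-benzyl-5-(2-hydroxyethyl)-4-methylthiazolium chloride (20 mol %), Et3N, 1,4-dioxane, 80 °C, N2
Reagents that add atoms: none
Why: In this Stetter reaction the thiazolium-derived carbene turns the aldehyde into its Breslow intermediate, an acyl anion equivalent that adds in conjugate fashion to the doubly activated alkene of 4 and forms the C4–C5 bond; the new C4 centre lies between ketone and ester and arises as the racemate, which is what step 4 needs.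

Step 4
Reactants: 5 rac-dimethyl 2-(14-acetoxytetradecanoyl)butanedioate
Product: 7 methyl (2R,3S)-2-(13-acetoxytridecyl)-5-oxotetrahydrofuran-3-carboxylate, via open-chain hydroxy diester 6 (not isolated)
Conditions: NADPH-dependent ketoreductase (panel hit), NADP+ (cat.), D-glucose, glucose dehydrogenase, KH2PO4/K2HPO4 buffer (0.2 M, pH 7.0), DMSO (15% v/v), 30 °C; extraction; then TsOH·H2O (cat.), toluene, 40 °C
Reagents that add atoms: none
Why: In neutral buffer the C4–H of 5, flanked by the ketone and an ester carbonyl, exchanges through the enol, so the two enantiomers interconvert while the ketoreductase binds one of them and transfers hydride from NADPH (regenerated by glucose dehydrogenase and glucose) to one face of the C5 carbonyl, giving hydroxy diester 6. The closest known reaction type is the ketoreductase-catalysed dynamic reductive kinetic resolution of α-substituted β-keto esters. On acid treatment the C5 hydroxyl of 6 attacks the CH2CO2Me carbonyl in a 5-exo-trig acyl substitution that forms the O1–C2 bond and expels methanol, whereas closure onto the C4 ester would require a four-membered ring. C5 (R) is set by the face of hydride delivery imposed by the active site, and C4 (S) by the enzyme's choice of one of the rapidly equilibrating enantiomers, the pairing that leads to the trans lactone, which is also the more stable C4 epimer. The step needs racemisation at C4 to outpace reduction of the disfavoured enantiomer and needs reduction to be confined to the ketone; the first is secured by the acidity of the doubly activated C4–H, which is lost once C5 is reduced so that 6 is configurationally fixed, and the second by the enzyme, which does not reduce esters. The unbranched chain resembles the fatty acyl substrates of (R)-3-hydroxyacyl-forming reductases, and the acetate lies thirteen carbons from the reacting centre.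

Step 5
Reactants: 7 methyl (2R,3S)-2-(13-acetoxytridecyl)-5-oxotetrahydrofuran-3-carboxylate
Product: 8 (2R,3S)-2-(13-hydroxytridecyl)-5-oxotetrahydrofuran-3-carboxylic acid
Conditions: 2 M H2SO4 (aq)/1,4-dioxane 1:1, reflux
Reagents that add atoms: water, O
Why: Acid-catalysed ester hydrolysis (AAC2) should cleave the methyl ester and the acetate while the γ-lactone, the favoured form of a γ-hydroxy acid in acid, is retained; sulfuric acid is chosen so that the freed primary alcohol cannot be converted into a chloride, and C4 can only drift toward the trans arrangement it already has.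

Step 6
Reactants: 8 (2R,3S)-2-(13-hydroxytridecyl)-5-oxotetrahydrofuran-3-carboxylic acid
Product: 9 (4S,5R)-5-(13-hydroxytridecyl)-2-oxotetrahydrofuran-3,4-dicarboxylic acid (C3 epimers, used crude)
Conditions: MeOMgOCO2Me (2 M in DMF, large excess), 130 °C, N2; then cold 2 M HCl
Reagents that add atoms: methyl magnesium carbonate, COC(=O)O[Mg]OC
Why: Lactone α-carboxylation with methyl magnesium carbonate is driven by a chelated magnesium enolate–carboxylate at C3, the hydroxyl and carboxyl groups travel as magnesium salts and return on acidification, and the new C3 centre is of no consequence because it becomes sp2 in step 7.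

Step 7
Reactants: 9 (4S,5R)-5-(13-hydroxytridecyl)-2-oxotetrahydrofuran-3,4-dicarboxylic acid
Product: 11 (2R,3S)-2-(13-hydroxytridecyl)-4-methylidene-5-oxotetrahydrofuran-3-carboxylic acid, via Mannich base 10 (not isolated)
Conditions: 37% aq. HCHO, N-methylaniline, NaOAc, AcOH, rt
Reagents that add atoms: formaldehyde, C=O
Why: In this decarboxylative Mannich methylenation the malonic-type acid adds to the iminium ion from formaldehyde and N-methylaniline to give 10, which fragments with loss of CO2 and the amine and places the double bond exocyclic at C3; the buffered room-temperature medium should leave C4 and C5 untouched.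

Step 8
Reactants: 11 (2R,3S)-2-(13-hydroxytridecyl)-4-methylidene-5-oxotetrahydrofuran-3-carboxylic acid
Product: 12 (2R,3S)-2-(13-acetoxytridecyl)-4-methylidene-5-oxotetrahydrofuran-3-carboxylic acid
Conditions: immobilised Candida antarctica lipase B, vinyl acetate, MTBE, 30 °C
Reagents that add atoms: vinyl acetate, C=COC(C)=O
Why: Lipase-catalysed transesterification with vinyl acetate, irreversible because the vinyl alcohol released tautomerises to acetaldehyde, should acylate the unhindered primary alcohol under neutral conditions, so that neither base-induced migration of the exocyclic double bond nor conjugate addition can occur, and the ring-bound α-branched acid is a poor acyl donor for the enzyme.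

**Compound list**

1 | 1,14-tetradecanediol | OCCCCCCCCCCCCCCO | starting material
2 | 14-hydroxytetradecyl acetate | CC(=O)OCCCCCCCCCCCCCCO | intermediate
3 | 14-oxotetradecyl acetate | CC(=O)OCCCCCCCCCCCCCC=O | intermediate
4 | dimethyl maleate | COC(=O)/C=C\C(=O)OC | starting material
5 | rac-dimethyl 2-(14-acetoxytetradecanoyl)butanedioate | COC(=O)CC(C(=O)OC)C(=O)CCCCCCCCCCCCCOC(C)=O | intermediate
6 | dimethyl (2S)-2-[(1R)-14-acetoxy-1-hydroxytetradecyl]butanedioate | COC(=O)C[C@H](C(=O)OC)[C@@H](CCCCCCCCCCCCCOC(C)=O)O | intermediate
7 | methyl (2R,3S)-2-(13-acetoxytridecyl)-5-oxotetrahydrofuran-3-carboxylate | O=C1C[C@H](C(=O)OC)[C@@H](CCCCCCCCCCCCCOC(C)=O)O1 | intermediate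
8 | (2R,3S)-2-(13-hydroxytridecyl)-5-oxotetrahydrofuran-3-carboxylic acid | O=C1C[C@H](C(=O)O)[C@@H](CCCCCCCCCCCCCO)O1 | intermediate
9 | (4S,5R)-5-(13-hydroxytridecyl)-2-oxotetrahydrofuran-3,4-dicarboxylic acid (C3 epimers) | OC(=O)C1C(=O)O[C@H](CCCCCCCCCCCCCO)[C@H]1C(=O)O | intermediate
10 | (4S,5R)-5-(13-hydroxytridecyl)-3-{[methyl(phenyl)amino]methyl}-2-oxotetrahydrofuran-3,4-dicarboxylic acid (C3 epimers) | CN(CC1(C(=O)O)C(=O)O[C@H](CCCCCCCCCCCCCO)[C@H]1C(=O)O)c1ccccc1 | intermediate
11 | (2R,3S)-2-(13-hydroxytridecyl)-4-methylidene-5-oxotetrahydrofuran-3-carboxylic acid | C=C1C(=O)O[C@H](CCCCCCCCCCCCCO)[C@H]1C(=O)O | intermediate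
12 | (2R,3S)-2-(13-acetoxytridecyl)-4-methylidene-5-oxotetrahydrofuran-3-carboxylic acid | C=C1C(=O)O[C@H](CCCCCCCCCCCCCOC(C)=O)[C@H]1C(=O)O | target

**Step count**

Total: 8 steps. Longest linear sequence: 8 steps from 1,14-tetradecanediol (dimethyl maleate is bought and enters in step 3).

**Steps most likely to fail**

Step 4. Three processes could defeat it:
- the enzyme may bind the lipophilic substrate poorly, so that conversion stalls;
- hydride may be delivered to the wrong face, or the wrong C4 enantiomer may be reduced;
- esterases in the enzyme preparation may hydrolyse the esters.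

The fallback sets out from 5 and uses asymmetric hydrogenation in place of the enzyme: RuCl2[(R)-BINAP], H2 (50 bar), MeOH, 50 °C. By analogy with simple 3-oxoalkanoates this ligand should fix C5 as R regardless of C4, giving 6 together with its C4 epimer dimethyl (2R)-2-[(1R)-14-acetoxy-1-hydroxytetradecyl]butanedioate F1. Lactonisation with catalytic TsOH·H2O in toluene then gives 7 and the cis lactone methyl (2R,3R)-2-(13-acetoxytridecyl)-5-oxotetrahydrofuran-3-carboxylate F2. Catalytic DBU in toluene at rt should epimerise F2 at C4, α to the ester, to the more stable trans isomer, so the sequence comes back to the route at 7. The same equilibration would also rescue an enzyme that is correct at C5 but prefers the other C4 enantiomer.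

Step 3. Acyloin self-condensation of the aliphatic aldehyde and base-promoted aldol reactions may outrun conjugate addition of the Breslow intermediate. The fallback sets out from 3 and 4 and replaces the polar umpolung by a radical hydroacylation: (nBu4N)4[W10O32] (2 mol %), MeCN, 365 nm, rt. The excited decatungstate abstracts the formyl hydrogen, the acyl radical adds to the electron-poor alkene, and back hydrogen transfer completes the chain. This gives 5 directly, where the route is rejoined; no compound outside the list is made (F0).

Step 8. Acylation may be slow because the free acid impairs the enzyme, and on prolonged exposure the exocyclic double bond may migrate into the ring or hydroxy acid molecules may esterify one another. The fallback sets out from 11 and masks the alkene before a conventional acetylation: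
- conjugate addition of thiophenol (PhSH, Et3N cat., THF, 0 °C) gives (2R,3S)-2-(13-hydroxytridecyl)-5-oxo-4-[(phenylsulfanyl)methyl]tetrahydrofuran-3-carboxylic acid F3;
- Ac2O/pyridine with aqueous work-up gives (2R,3S)-2-(13-acetoxytridecyl)-5-oxo-4-[(phenylsulfanyl)methyl]tetrahydrofuran-3-carboxylic acid F4;
- NaIO4 in MeOH/H2O at 0 °C gives the sulfoxide (2R,3S)-2-(13-acetoxytridecyl)-5-oxo-4-[(phenylsulfinyl)methyl]tetrahydrofuran-3-carboxylic acid F5;
- thermal syn-elimination in toluene at 100 °C, for which the only β-hydrogen is the one on the ring carbon, regenerates the exocyclic alkene and arrives at 12.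

**Further compounds**

F1 | step 4 | dimethyl (2R)-2-[(1R)-14-acetoxy-1-hydroxytetradecyl]butanedioate | COC(=O)C[C@@H](C(=O)OC)[C@@H](CCCCCCCCCCCCCOC(C)=O)O
F2 | step 4 | methyl (2R,3R)-2-(13-acetoxytridecyl)-5-oxotetrahydrofuran-3-carboxylate | O=C1C[C@@H](C(=O)OC)[C@@H](CCCCCCCCCCCCCOC(C)=O)O1
F0 | step 3 | none | none
F3 | step 8 | (2R,3S)-2-(13-hydroxytridecyl)-5-oxo-4-[(phenylsulfanyl)methyl]tetrahydrofuran-3-carboxylic acid (C4 epimers) | O=C1O[C@H](CCCCCCCCCCCCCO)[C@@H](C(=O)O)C1CSc1ccccc1
F4 | step 8 | (2R,3S)-2-(13-acetoxytridecyl)-5-oxo-4-[(phenylsulfanyl)methyl]tetrahydrofuran-3-carboxylic acid (C4 epimers) | O=C1O[C@H](CCCCCCCCCCCCCOC(C)=O)[C@@H](C(=O)O)C1CSc1ccccc1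
F5 | step 8 | (2R,3S)-2-(13-acetoxytridecyl)-5-oxo-4-[(phenylsulfinyl)methyl]tetrahydrofuran-3-carboxylic acid (C4 and sulfur epimers) | O=C1O[C@H](CCCCCCCCCCCCCOC(C)=O)[C@@H](C(=O)O)C1CS(=O)c1ccccc1
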